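## Structural features

The target is an eremophilane: a trans-fused decalin in which ring A (C1–C5, C10) and ring B (C5–C10) share the C5–C10 bond. It carries an angular methyl on quaternary C5, a secondary methyl on C4 and an isopropenyl group on C7. Seven stereocentres fall into two contiguous arrays. On ring A, C3–C4–C5–C10 carry an equatorial 3α-acyloxy group, an equatorial 4β-methyl cis to the axial 5β-methyl, and a 10α-hydrogen trans to that methyl. On ring B, C7–C8–C9 carry the equatorial isopropenyl group, the axial free hydroxyl and the equatorial second acyloxy group, all on the α face. The fragile parts are the two (Z)-hex-2-enoates (Z/E isomerisation, conjugate addition), the cis-8,9-diol monoester (acyl migration) and the isopropenyl group, which is β,γ to C8 and can slip into conjugation whenever C8 is a ketone under base. The real difficulty is the quaternary C5 wedged between the C4 and C10 stereocentres, together with a triol that must end differentiated (O3 and O9 acylated, O8 free). The key step uses the fact that C5 is the β-carbon of a ring A enone whose carbonyl is the future C3 oxygen: the neighbouring C10 stereocentre steers a vinyl nucleophile to the opposite face, and the resulting C3/C4 enolate accepts the C15 methyl. The vinyl group (C6) and the methallyl group on C10 (C9, C8, C7) are the masked aldehyde and methyl ketone from which ring B is closed.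

## Logic of the disconnections

28 ⇒ 27. No skeletal bond is cut; the two (Z)-alkenes of the esters are traced back to alkynes. The enoates are the most sensitive groups, so they are unveiled last and never meet base, fluoride or hydride. The forward reduction must add one equivalent of hydrogen cis to each alkyne and spare the C11=C12 alkene.

27 ⇒ 25 + 26. The two acyl–oxygen bonds at O3 and O9 are cut. This gives the bare C15 triol and two copies of one C6 acid. The forward step must acylate two equatorial hydroxyls and leave the axial, doubly flanked O8 free.

25 ⇒ 24 ⇒ 23. The two O–Si bonds and the C8–H bond are removed, so the triol becomes the bis-silyl ether of a C8 ketone. An axial carbinol is best made from a ketone, and the ketone also makes C7 and C9 addressable. The hydride must come from the equatorial side, and the two silyl ethers must survive enolate chemistry and fall together.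

23 ⇒ 20 + 21. The C7–C11 bond, α to the ketone, is cut. The three-carbon unit becomes a purchasable alkenyl bromide and the bicyclic ketone loses its C7 substituent. The forward step needs the enolate on the C7 side only, no migration of the new alkene into conjugation, and C7 settling equatorial.

20 ⇒ 19 ⇒ 18 ⇒ 16. The C9–O bond is cut, after notional removal of the silyl group and return of the C6=C7 double bond. In 16, C9 is the only position that can be deprotonated, so oxygenation is regiospecific. The oxidant must reach the α face.

16 ⇒ 15. The C6=C7 bond is cut as an aldol condensation and ring B opens. The bicycle becomes a monocycle carrying only the ring A stereocentres. The demand is light: only one six-membered closure is possible and the aldehyde cannot enolise.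

15 ⇒ 13. The two carbonyl groups are reconnected to terminal alkenes: the C6 aldehyde to a vinyl group and the C8 ketone to a methallyl group. Alkenes are inert to the basic and reducing steps that precede. Both must be cleaved in one operation without harming the silyl ether.

13 ⇒ 12 ⇒ 11. The O–Si bond and the C3–H bond are removed, restoring the C3 carbonyl that activates C4 and C5 in the key step. The reduction must give the equatorial alcohol although the axial approach is blocked by the C5 methyl, which calls for a thermodynamically controlled electron-transfer reduction.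

11 ⇒ 6 + 7 + 8. The C5–C6 and C4–C15 bonds are cut; they sit at the β- and α-carbons of the C3 carbonyl. The quaternary centre and two stereocentres disappear, leaving an enone with one stereocentre (C10) and two small reagents. The forward step needs addition anti to the C10 branch, methylation at C4 only, and an equilibration that brings the C4 methyl equatorial.

6 ⇒ 5 ⇒ 4. The C5–C14 bond is cut and the C4=C5 unsaturation is notionally removed. Compound 4, without the methyl, is reliably accessible in enantioenriched form by catalysis, which is not true of 6 itself. The enolate from the methyl addition must be trapped and dehydrogenated back toward C5 without touching the methallyl alkene or C10.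

4 ⇒ 3 ⇒ 1 + 2. The C4=C5 bond (aldol condensation) and the C1–C10 bond (Michael addition) are cut. Two achiral building blocks of six and four carbons remain, and C10 is set by the catalyst. The forward steps need high enantioselectivity and a cyclisation faster than enolisation of the aldehyde α-centre.

## Other disconnections considered

Alternative 1: The cut is C5–C10 and C3–C4 of ring A, with ring B as the tether. The forward step heats the (E,E,E)-trienal A1, in which the β,β-disubstituted enal C4=C5 is the dienophile and the 1-siloxydiene C10=C1–C2=C3 is tied to it through C6–C9 (dithiane at C8, silyl ether at C9), to give the octalin aldehyde A2.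
- In its favour: both rings and the C3, C4, C5 and C10 stereocentres arise in one step from an open chain, and the endo transition state gives the trans fusion. The cis relationship of C14 and C15 follows stereospecifically from the enal geometry. On this point it is better than the chosen plan, where C4 rests on an equilibration of modest bias.
- Against it: suprafacial addition to an (E,E)-diene ties the C3 oxygen cis to the C9 branch on C10, so A2 carries a 3β oxygen. The target needs 3α, so an inversion next to a substituted carbon would be required. C15 arrives as an aldehyde and must be reduced to a methyl in the presence of a dithiane. A trisubstituted enal forming a quaternary centre is a sluggish dienophile, and one remote stereocentre (C9) must control the π-face.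
- Comparison: after the cycloaddition the C1=C2 hydrogenation, dithiane removal, C7 isopropenylation, C8 reduction and the acylations remain, so the ring B work is equal to that of the chosen plan. The alternative is superior in bonds and stereocentres per step, inferior in functional-group fit, and probably longer.

Alternative 2: The cut is C8–C9. The forward step is a SmI2-mediated pinacol coupling of the dialdehyde A3 (C9 aldehyde on C10; C8 aldehyde at the end of the C6–C7 chain on C5, isopropenyl already on C7) to give the cis-diol A4.
- In its favour: both oxygens appear at the right oxidation level and cis to each other. Because the isopropenyl group is present before ring closure, no conjugation-prone β,γ-unsaturated ketone and no palladium enolate coupling are needed. On these points it is better than the chosen plan.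
- Against it: A3 has two enolisable α-branched aldehydes, one of them at the ring-fusion carbon C10. C7 must be set in an open chain by a separate asymmetric operation. The cis-diol could form on either face (α,α is needed; β,β is conceivable), which is not securely predictable.
- Comparison: ring A with its quaternary C5 would still need a conjugate addition of the kind used in the chosen plan. The end game (desilylation, selective bis-acylation, semihydrogenation) is identical, so the two are equal there. The alternative is shorter after ring closure and longer before it, with more stereochemical risk concentrated in one step.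

Alternative 3: The cut is C7–C8. The forward step is a Me2AlCl-promoted type 1 carbonyl-ene cyclisation of the α-silyloxy aldehyde A5 (C8 aldehyde; prenyl group on C5) to give A6.
- In its favour: the C7–C8 bond, the isopropenyl group and the C8 carbinol arise together without any enolate, and the chair transition state places the C7 substituent equatorial. For introducing C11–C13 it is better than the chosen plan.
- Against it: the same chair places the new hydroxyl equatorial (8β, trans to the isopropenyl group), so A6 is the 8-epimer. Correction by oxidation and bulky-hydride reduction adds two steps and passes through the same ketone as 23, so the conjugation risk is not avoided. The α-silyloxy aldehyde may epimerise at C9 or chelate the Lewis acid. A prenyl group on quaternary C5 cannot come from a simple conjugate addition because of allylic transposition.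
- Comparison: the final C8 reduction is identical in both plans (equal). Overall the step count is similar or higher.

Key step: step 5

Remarks on the chemistry:
- Eremophilane numbering is used for every compound (C14 on C5, C15 on C4, C11–C13 on C7); β is the face of the angular C5 methyl; TBS = tert-butyldimethylsilyl.
- 4-Methylpent-4-enal 1 is treated as a purchasable aldehyde.
- With the (S)-configured pyrrolidine catalyst the enamine should be attacked on the face remote from the diarylmethyl group, which corresponds to (S)-3; the mirror-image catalyst is equally available.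

## Route

Step 1
Reactants: 1 4-methylpent-4-enal; 2 but-3-en-2-one
Product: 3 (2S)-2-(2-methylprop-2-en-1-yl)-5-oxohexanal
Conditions: (S)-2-[methoxy(diphenyl)methyl]pyrrolidine (5 mol %), ethyl 3,4-dihydroxybenzoate (20 mol %), neat, 4 °C
Reagents that add atoms: none
Why: Enamine-catalysed Michael addition of an aldehyde to an enone; the E-enamine of 1 is attacked by 2 on the face away from the methoxydiphenylmethyl group, which should set C10 as (S) with high enantioselectivity, the catechol co-catalyst activating the enone by hydrogen bonding.

Step 2
Reactants: 3 (2S)-2-(2-methylprop-2-en-1-yl)-5-oxohexanal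
Product: 4 (4S)-4-(2-methylprop-2-en-1-yl)cyclohex-2-en-1-one
Conditions: aq KOH (0.1 M), Bu4NOH (cat.), Et2O–THF, 40 °C
Reagents that add atoms: none
Why: Intramolecular aldol condensation; only the methyl ketone enolate can reach the aldehyde through a six-membered ring, and dilute biphasic base should let cyclisation outpace enolisation at the α-stereocentre, which becomes the non-acidic C10 once the ring has closed.

Step 3
Reactants: 4 (4S)-4-(2-methylprop-2-en-1-yl)cyclohex-2-en-1-one
Product: 5 trimethyl{[(3S,4S)-3-methyl-4-(2-methylprop-2-en-1-yl)cyclohex-1-en-1-yl]oxy}silane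
Conditions: Me2CuLi (from MeLi and CuI), Me3SiCl, Et2O–THF, −78 °C; Et3N, aq NaHCO3
Reagents that add atoms: lithium dimethylcuprate [Li+].C[Cu-]C; chlorotrimethylsilane C[Si](C)(C)Cl
Why: Cuprate conjugate addition with in situ silyl trapping; the methyl (C14) should enter trans to the C10 branch, but this centre is erased in step 4, and the point of the step is the regiodefined silyl enol ether.

Step 4
Reactants: 5 trimethyl{[(3S,4S)-3-methyl-4-(2-methylprop-2-en-1-yl)cyclohex-1-en-1-yl]oxy}silane
Product: 6 (4S)-3-methyl-4-(2-methylprop-2-en-1-yl)cyclohex-2-en-1-one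
Conditions: IBX (2-iodoxybenzoic acid), 4-methoxypyridine N-oxide, DMSO, rt
Reagents that add atoms: none
Why: Dehydrogenation of a silyl enol ether to the enone by IBX (a metal-free counterpart of the Saegusa–Ito oxidation); the position of the enol ether fixes the new C4=C5 bond, C10 is not touched, and no divalent palladium is brought near the methallyl alkene.

Step 5
Reactants: 6 (4S)-3-methyl-4-(2-methylprop-2-en-1-yl)cyclohex-2-en-1-one; 7 vinylmagnesium bromide; 8 iodomethane
Product: 11 (2R,3S,4S)-2,3-dimethyl-4-(2-methylprop-2-en-1-yl)-3-vinylcyclohexan-1-one, via bromomagnesium enolate 9 (not isolated), via C4-epimeric ketone 10 (not isolated)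
Conditions: 7 (2.2 equiv), CuBr·SMe2 (1.1 equiv), THF–Me2S, −78 → −20 °C; 8 (5 equiv), DMPU, −20 °C → rt; crude: NaOMe, MeOH, rt
Reagents that add atoms: none
Why: Two equivalents of 7 and CuBr·SMe2 give the divinylcuprate, which adds to the enone through a copper–alkene complex and reductive elimination at the β-carbon C5, forming C5–C6 and the regiodefined enolate 9; this is the classical copper-mediated conjugate addition to a β,β-disubstituted cyclohexenone with C-alkylation of the enolate (vicinal difunctionalisation). No ring is closed. C5 is controlled by C10: allylic strain with the C5 methyl holds the methallyl group pseudoaxial and the cuprate enters antiperiplanar on the opposite face, so the vinyl group ends trans to the C9 branch, which is the future trans ring fusion. Enolate 9 is then methylated at C4 by SN2 attack on 8 (DMPU loosens the magnesium enolate), forming C4–C15. Kinetically the methyl is expected to enter anti to the axial angular methyl and give mainly 10, so C4 is set afterwards under thermodynamic control: NaOMe equilibrates the enolisable centre toward 11, whose chair carries the C4 methyl and the C10 side chain equatorial. The bias should be real but modest, because the equatorial methyl is gauche to both C5 substituents, so residual 10 is separated and returned to the equilibration. The step needs 1,4- over 1,2-addition and methylation at C4 rather than at C2 or oxygen: the first is secured by binding all of 7 to copper, the second by generating 9 regiospecifically and alkylating it with a small, soft electrophile before proton exchange.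

Step 6
Reactants: 11 (2R,3S,4S)-2,3-dimethyl-4-(2-methylprop-2-en-1-yl)-3-vinylcyclohexan-1-one
Product: 12 (1R,2R,3S,4S)-2,3-dimethyl-4-(2-methylprop-2-en-1-yl)-3-vinylcyclohexan-1-ol
Conditions: Li, NH3(l), THF, t-BuOH, −78 °C; NH4Cl
Reagents that add atoms: none
Why: Dissolving-metal reduction of a hindered cyclohexanone, which gives the thermodynamically preferred equatorial (3α) alcohol through ketyl and carbanion protonation; hydride reagents would instead attack from the equatorial side because the axial C5 methyl blocks the axial path. The isolated alkenes are not reduced and the proton donor suppresses enolisation at C4.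

Step 7
Reactants: 12 (1R,2R,3S,4S)-2,3-dimethyl-4-(2-methylprop-2-en-1-yl)-3-vinylcyclohexan-1-ol
Product: 13 tert-butyl{[(1R,2R,3S,4S)-2,3-dimethyl-4-(2-methylprop-2-en-1-yl)-3-vinylcyclohexyl]oxy}dimethylsilane
Conditions: t-BuMe2SiCl, imidazole, DMF, rt
Reagents that add atoms: tert-butyldimethylsilyl chloride CC(C)(C)[Si](C)(C)Cl
Why: Standard silylation of an equatorial secondary alcohol; the ether keeps O3 from forming a lactol with the C6 aldehyde made in step 8 and survives base, enolates and hydride.

Step 8
Reactants: 13 tert-butyl{[(1R,2R,3S,4S)-2,3-dimethyl-4-(2-methylprop-2-en-1-yl)-3-vinylcyclohexyl]oxy}dimethylsilane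
Product: 15 (1S,2R,3R,6S)-3-[(tert-butyldimethylsilyl)oxy]-1,2-dimethyl-6-(2-oxopropyl)cyclohexane-1-carbaldehyde, via bis-ozonide 14 (not isolated)
Conditions: O3, CH2Cl2, −78 °C; PPh3, −78 °C → rt
Reagents that add atoms: ozone [O-][O+]=O
Why: Ozonolysis with reductive work-up cleaves both unconjugated terminal alkenes in one operation, the vinyl group to the C6 aldehyde (non-enolisable, on quaternary C5) and the methallyl group to the C8 methyl ketone; no stereocentre is affected.

Step 9
Reactants: 15 (1S,2R,3R,6S)-3-[(tert-butyldimethylsilyl)oxy]-1,2-dimethyl-6-(2-oxopropyl)cyclohexane-1-carbaldehyde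
Product: 16 3α-(tert-butyldimethylsilyloxy)-11,12,13-trinoreremophil-6-en-8-one
Conditions: KOH, MeOH–THF, 0 °C → rt
Reagents that add atoms: none
Why: Intramolecular aldol condensation closing ring B by the C6–C7 bond; only the C7 methyl enolate can reach the aldehyde through a six-membered ring (the C9 enolate would give a four-membered ring), and E1cB dehydration gives the conjugated enone. C5 and C10 are not enolisable, so the trans fusion set in step 5 is kept.

Step 10
Reactants: 16 3α-(tert-butyldimethylsilyloxy)-11,12,13-trinoreremophil-6-en-8-one
Product: 18 3α-(tert-butyldimethylsilyloxy)-9α-hydroxy-11,12,13-trinoreremophil-6-en-8-one, via potassium dienolate 17 (not isolated)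
Conditions: KN(SiMe3)2, THF, −78 °C; 2-(phenylsulfonyl)-3-phenyloxaziridine, −78 °C; aq NH4Cl
Reagents that add atoms: 2-(phenylsulfonyl)-3-phenyloxaziridine O=S(=O)(N1OC1c1ccccc1)c1ccccc1
Why: α′-Hydroxylation of an enone through its kinetic enolate with an N-sulfonyloxaziridine; C9 is the only site that can be deprotonated (C7 is vinylic and the γ-position C5 is quaternary). Oxygen should be delivered to the α face because the angular β-methyl on C5 stands over the β face of the nearly flat dienolate, giving the pseudoequatorial 9α-alcohol.

Step 11
Reactants: 18 3α-(tert-butyldimethylsilyloxy)-9α-hydroxy-11,12,13-trinoreremophil-6-en-8-one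
Product: 19 3α,9α-bis(tert-butyldimethylsilyloxy)-11,12,13-trinoreremophil-6-en-8-one
Conditions: t-BuMe2SiOSO2CF3, 2,6-lutidine, CH2Cl2, −78 → 0 °C
Reagents that add atoms: tert-butyldimethylsilyl trifluoromethanesulfonate CC(C)(C)[Si](C)(C)OS(=O)(=O)C(F)(F)F
Why: Silylation of the α-ketol under non-enolising conditions blocks α-ketol rearrangement and makes the C9 side of the ketone the hindered one for step 13; the same silyl group on O3 and O9 allows one deprotection later.

Step 12
Reactants: 19 3α,9α-bis(tert-butyldimethylsilyloxy)-11,12,13-trinoreremophil-6-en-8-one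
Product: 20 3α,9α-bis(tert-butyldimethylsilyloxy)-11,12,13-trinoreremophilan-8-one
Conditions: H2 (1 atm), Pd/C, EtOAc, rt
Reagents that add atoms: none
Why: Heterogeneous hydrogenation of the enone C6=C7 bond; no stereocentre is created and the silyl ethers are stable in ethyl acetate.

Step 13
Reactants: 20 3α,9α-bis(tert-butyldimethylsilyloxy)-11,12,13-trinoreremophilan-8-one; 21 2-bromopropene
Product: 23 3α,9α-bis(tert-butyldimethylsilyloxy)eremophil-11-en-8-one, via lithium enolate 22 (not isolated)
Conditions: LiN(SiMe3)2 (2.2 equiv), toluene–THF, −78 → 0 °C; Pd2(dba)3 (2.5 mol %), P(t-Bu)3 (10 mol %), 21, rt; AcOH, −78 °C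
Reagents that add atoms: none
Why: Palladium-catalysed α-alkenylation of a ketone enolate: oxidative addition of 21 to zerovalent palladium, transmetalation with 22 and C–C reductive elimination form C7–C11. Deprotonation goes to the C7 methylene because C9 is tertiary and carries the bulky silyloxy group. C7 stays enolisable and should settle equatorial (α), since an axial isopropenyl group would be syn-diaxial to the angular methyl; the cold acidic quench protonates the product enolate at carbon before the alkene can move into conjugation.

Step 14
Reactants: 23 3α,9α-bis(tert-butyldimethylsilyloxy)eremophil-11-en-8-one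
Product: 24 3α,9α-bis(tert-butyldimethylsilyloxy)eremophil-11-en-8α-ol
Conditions: LiBH(s-Bu)3, THF, −78 °C; aq NaOH, H2O2, 0 °C
Reagents that add atoms: none
Why: Reduction of a cyclohexanone flanked by two equatorial substituents with a bulky trialkylborohydride; hydride arrives along the equatorial direction and gives the axial 8α-alcohol, cis to both neighbours.

Step 15
Reactants: 24 3α,9α-bis(tert-butyldimethylsilyloxy)eremophil-11-en-8α-ol
Product: 25 eremophil-11-ene-3α,8α,9α-triol
Conditions: Bu4NF, THF, rt → 45 °C
Reagents that add atoms: none
Why: Fluoride cleavage of both silyl ethers; any O9→O8 silyl migration under these conditions is harmless because both groups are removed, and the molecule holds no base-sensitive group at this stage.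

Step 16
Reactants: 25 eremophil-11-ene-3α,8α,9α-triol; 26 hex-2-ynoic acid
Product: 27 8α-hydroxyeremophil-11-ene-3α,9α-diyl bis(hex-2-ynoate)
Conditions: 26 (2.2 equiv), N,N′-diisopropylcarbodiimide, DMAP (5 mol %), CH2Cl2, −20 → 0 °C
Reagents that add atoms: none
Why: Carbodiimide (Steglich) esterification; the equatorial O3 and O9 hydroxyls should react well before the axial O8 hydroxyl, which is flanked by the C7 and C9 substituents and 1,3-diaxial to two ring hydrogens. The ynoic acid is used instead of the (Z)-enoic acid so that no nucleophilic catalyst can isomerise a (Z)-alkene.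

Step 17
Reactants: 27 8α-hydroxyeremophil-11-ene-3α,9α-diyl bis(hex-2-ynoate)
Product: 28 8α-hydroxyeremophil-11-ene-3α,9α-diyl bis[(2Z)-hex-2-enoate] (CNP0420276.1)
Conditions: H2 (1 atm), Pd/CaCO3 poisoned with Pb(OAc)2, quinoline, EtOAc, rt
Reagents that add atoms: none
Why: Syn-semihydrogenation of the two conjugated alkynes on poisoned palladium (Lindlar-type reduction) gives both (Z)-enoates; the 1,1-disubstituted C11=C12 alkene binds far more weakly and should be spared if hydrogen uptake is stopped at two equivalents.

## Compound list

1 | 4-methylpent-4-enal | CC(=C)CCC=O | starting material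
2 | but-3-en-2-one | CC(=O)C=C | starting material
3 | (2S)-2-(2-methylprop-2-en-1-yl)-5-oxohexanal | CC(=O)CC[C@H](C=O)CC(C)=C | intermediate
4 | (4S)-4-(2-methylprop-2-en-1-yl)cyclohex-2-en-1-one | O=C1C=C[C@H](CC(C)=C)CC1 | intermediate
5 | trimethyl{[(3S,4S)-3-methyl-4-(2-methylprop-2-en-1-yl)cyclohex-1-en-1-yl]oxy}silane | C[Si](C)(C)OC1=C[C@@H](C)[C@H](CC(C)=C)CC1 | intermediate
6 | (4S)-3-methyl-4-(2-methylprop-2-en-1-yl)cyclohex-2-en-1-one | CC1=CC(=O)CC[C@H]1CC(C)=C | intermediate
7 | vinylmagnesium bromide | C=C[Mg]Br | starting material
8 | iodomethane | CI | starting material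
9 | bromomagnesium (3S,4S)-3-methyl-4-(2-methylprop-2-en-1-yl)-3-vinylcyclohex-1-en-1-olate | C=C[C@]1(C)C=C(O[Mg]Br)CC[C@H]1CC(C)=C | intermediate (not isolated)
10 | (2S,3S,4S)-2,3-dimethyl-4-(2-methylprop-2-en-1-yl)-3-vinylcyclohexan-1-one (4α-methyl epimer) | C=C[C@]1(C)[C@H](C)C(=O)CC[C@H]1CC(C)=C | intermediate (not isolated)
11 | (2R,3S,4S)-2,3-dimethyl-4-(2-methylprop-2-en-1-yl)-3-vinylcyclohexan-1-one | C=C[C@]1(C)[C@@H](C)C(=O)CC[C@H]1CC(C)=C | intermediate
12 | (1R,2R,3S,4S)-2,3-dimethyl-4-(2-methylprop-2-en-1-yl)-3-vinylcyclohexan-1-ol | C=C[C@]1(C)[C@@H](C)[C@H](O)CC[C@H]1CC(C)=C | intermediate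
13 | tert-butyl{[(1R,2R,3S,4S)-2,3-dimethyl-4-(2-methylprop-2-en-1-yl)-3-vinylcyclohexyl]oxy}dimethylsilane | C=C[C@]1(C)[C@@H](C)[C@H](O[Si](C)(C)C(C)(C)C)CC[C@H]1CC(C)=C | intermediate
14 | bis-ozonide of 13 (both alkenes as 1,2,4-trioxolanes; trioxolane carbons unassigned) | O1OC(OC1)[C@]2(C)[C@@H](C)[C@H](O[Si](C)(C)C(C)(C)C)CC[C@H]2CC3(C)OCOO3 | intermediate (not isolated)
15 | (1S,2R,3R,6S)-3-[(tert-butyldimethylsilyl)oxy]-1,2-dimethyl-6-(2-oxopropyl)cyclohexane-1-carbaldehyde | O=C[C@]1(C)[C@@H](C)[C@H](O[Si](C)(C)C(C)(C)C)CC[C@H]1CC(C)=O | intermediate
16 | 3α-(tert-butyldimethylsilyloxy)-11,12,13-trinoreremophil-6-en-8-one (4β,5β-dimethyl; 10α-H) | O=C1C=C[C@]2(C)[C@@H](C)[C@H](O[Si](C)(C)C(C)(C)C)CC[C@H]2C1 | intermediate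
17 | potassium 6,8(9)-dienolate of 16 | [K+].[O-]C=1C=C[C@]2(C)[C@@H](C)[C@H](O[Si](C)(C)C(C)(C)C)CC[C@H]2C=1 | intermediate (not isolated)
18 | 3α-(tert-butyldimethylsilyloxy)-9α-hydroxy-11,12,13-trinoreremophil-6-en-8-one | O=C1C=C[C@]2(C)[C@@H](C)[C@H](O[Si](C)(C)C(C)(C)C)CC[C@H]2[C@@H]1O | intermediate
19 | 3α,9α-bis(tert-butyldimethylsilyloxy)-11,12,13-trinoreremophil-6-en-8-one | O=C1C=C[C@]2(C)[C@@H](C)[C@H](O[Si](C)(C)C(C)(C)C)CC[C@H]2[C@@H]1O[Si](C)(C)C(C)(C)C | intermediate
20 | 3α,9α-bis(tert-butyldimethylsilyloxy)-11,12,13-trinoreremophilan-8-one | O=C1CC[C@]2(C)[C@@H](C)[C@H](O[Si](C)(C)C(C)(C)C)CC[C@H]2[C@@H]1O[Si](C)(C)C(C)(C)C | intermediate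
21 | 2-bromopropene | CC(Br)=C | starting material
22 | lithium 7-en-8-olate of 20 | [Li+].[O-]C1=CC[C@]2(C)[C@@H](C)[C@H](O[Si](C)(C)C(C)(C)C)CC[C@H]2[C@@H]1O[Si](C)(C)C(C)(C)C | intermediate (not isolated)
23 | 3α,9α-bis(tert-butyldimethylsilyloxy)eremophil-11-en-8-one (7α-isopropenyl) | C=C(C)[C@@H]1C[C@]2(C)[C@@H](C)[C@H](O[Si](C)(C)C(C)(C)C)CC[C@H]2[C@H](O[Si](C)(C)C(C)(C)C)C1=O | intermediate
24 | 3α,9α-bis(tert-butyldimethylsilyloxy)eremophil-11-en-8α-ol | C=C(C)[C@@H]1C[C@]2(C)[C@@H](C)[C@H](O[Si](C)(C)C(C)(C)C)CC[C@H]2[C@H](O[Si](C)(C)C(C)(C)C)[C@@H]1O | intermediate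
25 | eremophil-11-ene-3α,8α,9α-triol | C=C(C)[C@@H]1C[C@]2(C)[C@@H](C)[C@H](O)CC[C@H]2[C@H](O)[C@@H]1O | intermediate
26 | hex-2-ynoic acid | CCCC#CC(O)=O | starting material
27 | 8α-hydroxyeremophil-11-ene-3α,9α-diyl bis(hex-2-ynoate) | C=C(C)[C@@H]1C[C@]2(C)[C@@H](C)[C@H](OC(=O)C#CCCC)CC[C@H]2[C@H](OC(=O)C#CCCC)[C@@H]1O | intermediate
28 | (3R,4R,5R,7S,8R,9S,10R)-8-hydroxyeremophil-11-ene-3,9-diyl bis[(2Z)-hex-2-enoate] (CNP0420276.1) | C=C(C)[C@@H]1C[C@]2(C)[C@@H](C)[C@H](OC(=O)/C=C\CCC)CC[C@H]2[C@H](OC(=O)/C=C\CCC)[C@@H]1O | target

## Step count and least certain steps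

Total step count: 17. Longest linear sequence: 17 steps (1 and 2 to 28).

Step 5 (key step). Three processes may fail:
- Slow conjugate addition at the hindered, γ-branched β,β-disubstituted enone.
- Sluggish alkylation of the magnesium enolate, which lets proton exchange move the methyl to C2.
- Poor control at C4: kinetic methylation anti to the axial angular methyl, then an equilibrium of only modest bias, because the equatorial methyl is gauche to both C5 substituents and the unwanted epimer can relieve strain by ring inversion.

Fallback: set out from 6 and carry out the same cuprate addition, but intercept enolate 9 with dimethyl(methylidene)ammonium iodide to give the Mannich base F1. Quaternisation with MeI and elimination with NaHCO3 give the α-methylene ketone F2. Conjugate reduction of F2 with LiBH(s-Bu)3 at −78 °C regenerates the C3–C4 enolate, now bearing C15, and protonation with 2,6-di-tert-butylphenol should deliver hydrogen anti to the axial C5 methyl, so that C4 is set by kinetic protonation and not by equilibration. The route is rejoined at 11.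

Step 13. The enolate may lose its regiochemical integrity (proton transfer to C9 or O-to-O silyl transfer), the coupling may stall at the hindered enolate, and the excess base may move the new C11=C12 bond into conjugation with C8 or leave a C7 epimer mixture. Fallback: set out from 19. Iodination with I2 and pyridine gives the α-iodoenone F3. Suzuki–Miyaura coupling of F3 with isopropenylboronic acid pinacol ester (PdCl2(dppf), K3PO4) forms C7–C11 on an sp2 carbon and gives the dienone F4. Conjugate reduction of the C6=C7 bond of F4 with [(Ph3P)CuH]6 and protonation rejoin the route at 23, with no strong base meeting the β,γ-unsaturated ketone.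

Step 16. Discrimination among three secondary hydroxyls may be insufficient (over-acylation at O8 or incomplete reaction at O9), the acyl group may migrate from O9 to O8 across the cis-diol, and DMAP may add to the ynoate. Fallback: set out from 24 and protect O8 with 4-methoxybenzyl trichloroacetimidate and Sc(OTf)3 (cat.) to give the 8-O-(4-methoxybenzyl) ether F5. Bu4NF gives the 3,9-diol F6, which is acylated with 26 as in step 16 to give the diester F7, with no selectivity required. DDQ removes the benzyl ether and the route is rejoined at 27.

Step 10. Oxygen may be delivered partly to the β face, the enolate may add to the sulfonimine by-product, or over-oxidation may occur. A 9β epimer would be self-correcting after step 12, since an axial 9β-silyloxy group is syn-diaxial to the angular methyl and the centre is enolisable. Fallback: set out from 16 and use radical α′-acetoxylation with Mn(OAc)3 in benzene at reflux, which proceeds through a manganese enolate and an α-keto radical and should give the equatorial 9α-acetoxy enone F8. Methanolysis (K2CO3, MeOH, 0 °C) rejoins the route at 18.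

## Further compounds

F1 | step 5 | (3S,4S)-2-[(dimethylamino)methyl]-3-methyl-4-(2-methylprop-2-en-1-yl)-3-vinylcyclohexan-1-one (C2 unassigned) | C=C[C@]1(C)C(CN(C)C)C(=O)CC[C@H]1CC(C)=C
F2 | step 5 | (3S,4S)-3-methyl-2-methylidene-4-(2-methylprop-2-en-1-yl)-3-vinylcyclohexan-1-one | C=C[C@]1(C)C(=C)C(=O)CC[C@H]1CC(C)=C
F3 | step 13 | 3α,9α-bis(tert-butyldimethylsilyloxy)-7-iodo-11,12,13-trinoreremophil-6-en-8-one | O=C1C(I)=C[C@]2(C)[C@@H](C)[C@H](O[Si](C)(C)C(C)(C)C)CC[C@H]2[C@@H]1O[Si](C)(C)C(C)(C)C
F4 | step 13 | 3α,9α-bis(tert-butyldimethylsilyloxy)eremophila-6,11-dien-8-one | O=C1C(C(C)=C)=C[C@]2(C)[C@@H](C)[C@H](O[Si](C)(C)C(C)(C)C)CC[C@H]2[C@@H]1O[Si](C)(C)C(C)(C)C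
F5 | step 16 | 3α,9α-bis(tert-butyldimethylsilyloxy)-8α-(4-methoxybenzyloxy)eremophil-11-ene | C=C(C)[C@@H]1C[C@]2(C)[C@@H](C)[C@H](O[Si](C)(C)C(C)(C)C)CC[C@H]2[C@H](O[Si](C)(C)C(C)(C)C)[C@@H]1OCc3ccc(OC)cc3
F6 | step 16 | 8α-(4-methoxybenzyloxy)eremophil-11-ene-3α,9α-diol | C=C(C)[C@@H]1C[C@]2(C)[C@@H](C)[C@H](O)CC[C@H]2[C@H](O)[C@@H]1OCc3ccc(OC)cc3
F7 | step 16 | 8α-(4-methoxybenzyloxy)eremophil-11-ene-3α,9α-diyl bis(hex-2-ynoate) | C=C(C)[C@@H]1C[C@]2(C)[C@@H](C)[C@H](OC(=O)C#CCCC)CC[C@H]2[C@H](OC(=O)C#CCCC)[C@@H]1OCc3ccc(OC)cc3
F8 | step 10 | 9α-acetoxy-3α-(tert-butyldimethylsilyloxy)-11,12,13-trinoreremophil-6-en-8-one | O=C1C=C[C@]2(C)[C@@H](C)[C@H](O[Si](C)(C)C(C)(C)C)CC[C@H]2[C@@H]1OC(C)=O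
A1 | alternative 1 | (2E,8E,10E)-7,11-bis(tert-butyldimethylsilyloxy)-3-methylundeca-2,8,10-trienal with a 1,3-dithiane at chain C6 (eremophilane C8) | O=C/C=C(\C)CCC1(SCCCS1)[C@@H](O[Si](C)(C)C(C)(C)C)/C=C/C=C/O[Si](C)(C)C(C)(C)C
A2 | alternative 1 | trans-fused octalin carbaldehyde: 3β,9α-bis(tert-butyldimethylsilyloxy)-8,8-(propane-1,3-diyldithio)-11,12,13-trinoreremophil-1-en-15-al | C1C[C@]2(C)[C@@H](C=O)[C@@H](O[Si](C)(C)C(C)(C)C)C=C[C@H]2[C@H](O[Si](C)(C)C(C)(C)C)C13SCCCS3
A3 | alternative 2 | ring A dialdehyde: 3α-(tert-butyldimethylsilyloxy)-8,9-seco-eremophil-11-ene-8,9-dial | C=C(C)[C@@H](C=O)C[C@]1(C)[C@@H](C)[C@H](O[Si](C)(C)C(C)(C)C)CC[C@H]1C=O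
A4 | alternative 2 | 3α-(tert-butyldimethylsilyloxy)eremophil-11-ene-8α,9α-diol | C=C(C)[C@@H]1C[C@]2(C)[C@@H](C)[C@H](O[Si](C)(C)C(C)(C)C)CC[C@H]2[C@H](O)[C@@H]1O
A5 | alternative 3 | ring A aldehyde: 3α,9α-bis(tert-butyldimethylsilyloxy)-7,8-seco-eremophil-7(11)-en-8-al | CC(C)=CC[C@]1(C)[C@@H](C)[C@H](O[Si](C)(C)C(C)(C)C)CC[C@H]1[C@H](O[Si](C)(C)C(C)(C)C)C=O
A6 | alternative 3 | 3α,9α-bis(tert-butyldimethylsilyloxy)eremophil-11-en-8β-ol | C=C(C)[C@@H]1C[C@]2(C)[C@@H](C)[C@H](O[Si](C)(C)C(C)(C)C)CC[C@H]2[C@H](O[Si](C)(C)C(C)(C)C)[C@H]1O
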